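The coupling partner is charged at less than the substrate, so it is the limiting reagent and the quantity to watch in beta and theta is the fraction of it left, f.

| setting | summer | dawn | winter | beta | theta |
|---|---|---|---|---|---|
| substrate | 0.10 M | 0.10 M | 0.10 M | 0.10 M | 0.10 M |
| coupling partner | 0.040 M | 0.090 M | 0.060 M | 0.0600 M | 0.0600 M |
| free catalyst | 0.20 mM | 0.20 mM | 0.10 mM | 0.20 mM | 0.20 mM |
| added ligand | 0.29 mM | 0.29 mM | 0.29 mM | 0.29 mM | 0.29 mM |
| remark | run made earlier | run made earlier | run made earlier |  |  |
| time |  |  |  | 40 h | 80 h |

| run | time / h | catalyst intermediate D / % | target / % | catalyst intermediate B / % | substrate / % |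
|---|---|---|---|---|---|
| summer | 6.00 | 0.8 | 6.6 | 0.6 | 92.5 |
| summer | 15.0 | 0.4 | 15.9 | 0.1 | 83.5 |
| summer | 20.0 | 0 | 21.0 | 0 | 79.7 |
| summer | 30.0 | 0 | 27.3 | 0.5 | 73.4 |
| summer | 40.0 | 0 | 32.5 | 0.3 | 68.2 |
| summer | 50.0 | 0 | 35.8 | 0.1 | 64.9 |
| dawn | 2.50 | 0 | 3.8 | 0.9 | 95.3 |
| dawn | 8.00 | 0 | 12.2 | 0 | 86.5 |
| dawn | 15.0 | 0 | 22.7 | 0 | 77.1 |
| dawn | 20.0 | 0 | 29.2 | 0.5 | 70.5 |
| dawn | 30.0 | 0 | 41.9 | 0.6 | 59.9 |
| dawn | 40.0 | 0.1 | 51.3 | 0.3 | 48.8 |
| dawn | 50.0 | 0.4 | 60.7 | 0.6 | 39.7 |
| winter | 10.0 | 0.4 | 6.7 | 0.7 | 93.4 |
| winter | 20.0 | 0.4 | 13.3 | 0.3 | 87.6 |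
| winter | 30.0 | 0.1 | 19.0 | 0.3 | 80.5 |
| winter | 40.0 | 0.4 | 24.4 | 0.9 | 75.9 |
| winter | 50.0 | 0 | 29.6 | 0.4 | 71.2 |

(scatter of a reading: 0.5 percentage points)

1. which of these there is most of at the end, counted by the substrate in it, beta (substrate / catalyst intermediate B / catalyst intermediate D / target)
2. which of these there is most of at the end, counted by the substrate in it, theta (substrate / catalyst intermediate B / catalyst intermediate D / target)
3. amount of the one of these that there is most of at the end, in percent of the substrate charged, beta
4. amount of the one of these that there is most of at the end, in percent of the substrate charged, theta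

- what may be going on: coupling partner + free catalyst -> catalyst intermediate A; substrate + catalyst intermediate A -> catalyst intermediate B; catalyst intermediate B <-> catalyst intermediate C; catalyst intermediate C -> by-product + catalyst intermediate D; catalyst intermediate D -> free catalyst + target; free catalyst + added ligand <-> idle complex

First take the main step alone, with substrate and coupling partner used one for one. Target then stops at 60.0% of the substrate charge. Target equals substrate at the crossover fraction, the share of partner still free at that moment. With S and P the charges of substrate and partner: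

f× = (P − S/2)/P = 16.7%

Above f× substrate leads; below it target leads.

Next add a rate. The early readings of summer and dawn average r = 0.0131 h⁻¹, as a fraction of the substrate charge. Held constant, r gives beta:

x = r·t = 52.5%, f = 12.5%

That is below f×, so a constant rate puts target ahead in beta. But summer's rate reads 0.0110 h⁻¹ at first and 0.00330 h⁻¹ over its last interval, while its partner is used. At r, beta's partner reaches summer's charge after about 15.2 h, and my reckoning then follows summer's readings, although beta then holds less substrate than summer did at its start:

beta: x = 44.0%, f = 26.7%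

This is above f×, so beta keeps substrate in the lead at about 56.0%. By the same shift theta reaches summer's last reading at about 65.2 h, before its own end, with f = 7.00%, below f×. My reckoning therefore has target ahead in theta, with about 55.8% at that moment and the cap of 60.0% above it at 80 h.

Last come catalyst and added ligand. Summer and dawn carry the charges of both that beta and theta have, so my reckoning adds no term for them. Winter, with 0.10 mM of catalyst, reads 0.00665 h⁻¹, about half of r.

The forecast differs from this reckoning: substrate at 57% for beta and target at 57.8% for theta, holding that “the order in partner is saturating”.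

Beta gives 57.6% substrate and 42.3% target; theta gives 57.4% target and 42.6% substrate.

    coupling partner + free catalyst → catalyst intermediate A (k = 440 M⁻¹ h⁻¹)
    substrate + catalyst intermediate A → catalyst intermediate B (k = 350 M⁻¹ h⁻¹)
    catalyst intermediate B ⇌ catalyst intermediate C (K = 25.0, k = 27.0 h⁻¹)
    catalyst intermediate C → by-product + catalyst intermediate D (k = 550 h⁻¹)
    catalyst intermediate D → free catalyst + target (k = 36.0 h⁻¹)
    free catalyst + added ligand ⇌ idle complex (K = 2000 M⁻¹, k = 100 M⁻¹ h⁻¹)

Free partner stands at 29% in beta, 13 percentage points above f×, and at 4.3% in theta, below f×. A neighbouring flask, theta with 0.24 M of partner, has 2.40 equiv of partner to substrate and an f× of 79.2%. Its free partner ends at 61%, below that line, and target leads with 94.0%.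

(The numbers in the tables were computed on assumed constants.)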